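**Assumption:** the target SMILES has no stereocentre and no stereogenic double bond, so eryvarin Q is achiral and no enantiocontrol is needed; the stereocentres of intermediates 7 and 9–12 are racemic or mixed and are erased by step 7.

## Retrosynthetic overview

1. Both prenyl groups are put on last by a double Stille coupling of dibromo-triphenol 14; the two C–Br handles are carried from the first steps.
2. The 2-aryl-3-formylbenzofuran 13 is not made by formylating a preformed 2-arylbenzofuran (the usual Sonogashira/cyclisation–Vilsmeier route); it comes from acid-mediated ring-opening/recyclisation of the 3-aroyl-2-methoxy-2,3-dihydrobenzofuran 11.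
3. Key step: 11 derives from β-keto acetal 9, made from chalcone 8 by a hypervalent-iodine oxidative 1,2-aryl shift that forms the C3–C3a bond and delivers the future CHO carbon.
4. Chalcone 8 comes from a Claisen–Schmidt condensation of bromoacetophenone 2 and MOM-protected bromosalicylaldehyde 6.
5. Ring order: both benzene rings are bought; the only ring built is the furan (transient dihydrofuran acetal in step 6, aromatic furan in step 7).

## Route

**Step 1**
Reactants: 1 1-(2,4-dimethoxyphenyl)ethanone
Product: 2 1-(5-bromo-2,4-dimethoxyphenyl)ethanone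
Conditions: NBS (1.05 equiv), MeCN, rt, dark
Reagents that add atoms: N-bromosuccinimide (O=C1CCC(=O)N1Br)
Why: Electrophilic aromatic bromination (SEAr) goes to C5, para to the 2-OMe and ortho to the 4-OMe, because C3 is flanked by both methoxy groups and NBS in MeCN brominates the activated ring rather than the ketone α-position.

**Step 2**
Reactants: 3 2-bromobenzene-1,3-diol
Product: 5 3-bromo-2,4-dihydroxybenzaldehyde, via aryl iminium chloride 4 (not isolated)
Conditions: POCl3 (1.2 equiv), DMF (1.5 equiv), MeCN, 0 °C → rt; then H2O, 50 °C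
Reagents that add atoms: N,N-dimethylformamide (CN(C)C=O); water (O)
Why: Vilsmeier–Haack formylation can only occur at the equivalent C4/C6 positions (ortho/para to the two OH groups; C2 carries Br and C5 is meta to both), and aqueous hydrolysis of iminium 4 releases the aldehyde.

**Step 3**
Reactants: 5 3-bromo-2,4-dihydroxybenzaldehyde
Product: 6 3-bromo-2,4-bis(methoxymethoxy)benzaldehyde
Conditions: NaH (2.5 equiv), MOMCl (2.5 equiv), DMF, 0 °C → rt
Reagents that add atoms: chloromethyl methyl ether (COCCl)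
Why: Williamson-type O-alkylation of both phenoxides, with NaH used because the 2-OH is hydrogen-bonded to the aldehyde and flanked by Br; the non-enolisable aldehyde and the aryl bromide are inert.

**Step 4**
Reactants: 2 1-(5-bromo-2,4-dimethoxyphenyl)ethanone; 6 3-bromo-2,4-bis(methoxymethoxy)benzaldehyde
Product: 8 (E)-3-[3-bromo-2,4-bis(methoxymethoxy)phenyl]-1-(5-bromo-2,4-dimethoxyphenyl)prop-2-en-1-one, via aldol adduct 7 (not isolated)
Conditions: KOH (50% aq), EtOH, rt
Reagents that add atoms: none
Why: Claisen–Schmidt (crossed aldol) condensation in which only ketone 2 can enolise and only 6 is an aldehyde acceptor, E1cB dehydration of 7 giving the thermodynamically favoured E-enone while MOM ethers, methyl ethers and aryl bromides are base-stable.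

**Step 5**
Reactants: 8 (E)-3-[3-bromo-2,4-bis(methoxymethoxy)phenyl]-1-(5-bromo-2,4-dimethoxyphenyl)prop-2-en-1-one
Product: 9 2-[3-bromo-2,4-bis(methoxymethoxy)phenyl]-1-(5-bromo-2,4-dimethoxyphenyl)-3,3-dimethoxypropan-1-one (racemic)
Conditions: PhI(OH)OTs (1.2 equiv), MeOH, rt
Reagents that add atoms: methanol (CO)
Why: Hypervalent-iodine oxidative rearrangement of a chalcone (1,2-aryl migration), in which methanol adds at Cβ, iodine(III) binds Cα and the electron-rich 2,4-dialkoxyaryl group shifts from Cβ to Cα with loss of PhI while a second methanol caps the oxocarbenium as the dimethyl acetal; the isolated prenyl-free substrate has no competing alkene and the new stereocentre (racemic) is erased in step 7.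

**Step 6**
Reactants: 9 2-[3-bromo-2,4-bis(methoxymethoxy)phenyl]-1-(5-bromo-2,4-dimethoxyphenyl)-3,3-dimethoxypropan-1-one
Product: 11 (7-bromo-6-hydroxy-2-methoxy-2,3-dihydro-1-benzofuran-3-yl)(5-bromo-2,4-dimethoxyphenyl)methanone (racemic diastereomer mixture), via bisphenol keto acetal 10 (not isolated)
Conditions: HCl (0.2 M in MeOH), rt, stopped as soon as 9 and 10 are consumed
Reagents that add atoms: none
Why: Acid-catalysed acetal exchange with methanol removes both MOM groups and the freed 2-OH closes at once onto the neighbouring dimethyl acetal (5-membered transacetalisation), room temperature and an early quench keeping the mixed acetal from aromatising to the unwanted 3-aroylbenzofuran.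

**Step 7**
Reactants: 11 (7-bromo-6-hydroxy-2-methoxy-2,3-dihydro-1-benzofuran-3-yl)(5-bromo-2,4-dimethoxyphenyl)methanone
Product: 13 7-bromo-2-(5-bromo-2,4-dimethoxyphenyl)-6-hydroxy-1-benzofuran-3-carbaldehyde, via keto aldehyde 12 (not isolated)
Conditions: p-TsOH·H2O (1 equiv), (CF3)2CHOH, rt
Reagents that add atoms: water (O)
Why: Acid-mediated ring-opening/recyclisation–dehydration in the strongly ionising, non-basic solvent HFIP, where the cyclic acetal opens to keto aldehyde 12, the phenol attacks the protonated aryl-stabilised ketone and loss of water aromatises the furan with the formyl group left at C3 (known behaviour of 3-acyl-2-alkoxy-2,3-dihydrobenzofurans, which give the 3-acyl isomer only in basic or weakly acidic media).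

**Step 8**
Reactants: 13 7-bromo-2-(5-bromo-2,4-dimethoxyphenyl)-6-hydroxy-1-benzofuran-3-carbaldehyde
Product: 14 7-bromo-2-(5-bromo-2,4-dihydroxyphenyl)-6-hydroxy-1-benzofuran-3-carbaldehyde
Conditions: BBr3 (6 equiv), CH2Cl2, −78 °C → rt; then ice/H2O
Reagents that add atoms: none
Why: Lewis-acid cleavage of both aryl methyl ethers by BBr3 (aryloxyborane plus MeBr, hydrolysed on work-up), carried out before any acid-sensitive prenyl group is present, with aryl bromides inert and any aldehyde–boron adduct reverting to CHO in water.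

**Step 9**
Reactants: 14 7-bromo-2-(5-bromo-2,4-dihydroxyphenyl)-6-hydroxy-1-benzofuran-3-carbaldehyde; 15 tributyl(3-methylbut-2-en-1-yl)stannane
Product: 17 eryvarin Q 2-[2,4-dihydroxy-5-(3-methylbut-2-en-1-yl)phenyl]-6-hydroxy-7-(3-methylbut-2-en-1-yl)-1-benzofuran-3-carbaldehyde, via mono-prenyl bromide 16 (not isolated)
Conditions: 15 (3.5 equiv), PdCl2(dppf) (10 mol %), DMF, 100 °C, degassed
Reagents that add atoms: none
Why: Double Stille (Migita–Kosugi–Stille) cross-coupling under neutral conditions that tolerate free phenols and the aldehyde, with reductive elimination from the prenyl–Pd–aryl species at the unsubstituted allyl terminus giving linear prenyl groups exactly at the two brominated carbons (C5' and C7).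

## Compound list

1 | 1-(2,4-dimethoxyphenyl)ethanone | CC(=O)c1ccc(OC)cc1OC | starting material
2 | 1-(5-bromo-2,4-dimethoxyphenyl)ethanone | CC(=O)c1cc(Br)c(OC)cc1OC | intermediate
3 | 2-bromobenzene-1,3-diol (2-bromoresorcinol) | Oc1cccc(O)c1Br | starting material
4 | [(3-bromo-2,4-dihydroxyphenyl)methylidene]dimethylazanium chloride | C[N+](C)=Cc1ccc(O)c(Br)c1O.[Cl-] | intermediate (not isolated)
5 | 3-bromo-2,4-dihydroxybenzaldehyde | O=Cc1ccc(O)c(Br)c1O | intermediate
6 | 3-bromo-2,4-bis(methoxymethoxy)benzaldehyde | COCOc1ccc(C=O)c(OCOC)c1Br | intermediate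
7 | 3-[3-bromo-2,4-bis(methoxymethoxy)phenyl]-1-(5-bromo-2,4-dimethoxyphenyl)-3-hydroxypropan-1-one (racemic) | COCOc1ccc(C(O)CC(=O)c2cc(Br)c(OC)cc2OC)c(OCOC)c1Br | intermediate (not isolated)
8 | (E)-3-[3-bromo-2,4-bis(methoxymethoxy)phenyl]-1-(5-bromo-2,4-dimethoxyphenyl)prop-2-en-1-one | COCOc1ccc(/C=C/C(=O)c2cc(Br)c(OC)cc2OC)c(OCOC)c1Br | intermediate
9 | 2-[3-bromo-2,4-bis(methoxymethoxy)phenyl]-1-(5-bromo-2,4-dimethoxyphenyl)-3,3-dimethoxypropan-1-one (racemic) | COCOc1ccc(C(C(OC)OC)C(=O)c2cc(Br)c(OC)cc2OC)c(OCOC)c1Br | intermediate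
10 | 2-(3-bromo-2,4-dihydroxyphenyl)-1-(5-bromo-2,4-dimethoxyphenyl)-3,3-dimethoxypropan-1-one (racemic) | COC(OC)C(c1ccc(O)c(Br)c1O)C(=O)c1cc(Br)c(OC)cc1OC | intermediate (not isolated)
11 | (7-bromo-6-hydroxy-2-methoxy-2,3-dihydro-1-benzofuran-3-yl)(5-bromo-2,4-dimethoxyphenyl)methanone (racemic, cis/trans mixture) | COC1Oc2c(Br)c(O)ccc2C1C(=O)c1cc(Br)c(OC)cc1OC | intermediate
12 | 2-(3-bromo-2,4-dihydroxyphenyl)-3-(5-bromo-2,4-dimethoxyphenyl)-3-oxopropanal (racemic) | O=CC(c1ccc(O)c(Br)c1O)C(=O)c1cc(Br)c(OC)cc1OC | intermediate (not isolated)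
13 | 7-bromo-2-(5-bromo-2,4-dimethoxyphenyl)-6-hydroxy-1-benzofuran-3-carbaldehyde | O=Cc1c(-c2cc(Br)c(OC)cc2OC)oc2c(Br)c(O)ccc12 | intermediate
14 | 7-bromo-2-(5-bromo-2,4-dihydroxyphenyl)-6-hydroxy-1-benzofuran-3-carbaldehyde | O=Cc1c(-c2cc(Br)c(O)cc2O)oc2c(Br)c(O)ccc12 | intermediate
15 | tributyl(3-methylbut-2-en-1-yl)stannane | CCCC[Sn](CCCC)(CCCC)CC=C(C)C | starting material
16 | 7-bromo-2-[2,4-dihydroxy-5-(3-methylbut-2-en-1-yl)phenyl]-6-hydroxy-1-benzofuran-3-carbaldehyde (less hindered C5'–Br assumed to couple first) | CC(C)=CCc1cc(-c2oc3c(Br)c(O)ccc3c2C=O)c(O)cc1O | intermediate (not isolated)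
17 | eryvarin Q, 2-[2,4-dihydroxy-5-(3-methylbut-2-en-1-yl)phenyl]-6-hydroxy-7-(3-methylbut-2-en-1-yl)-1-benzofuran-3-carbaldehyde (achiral) | CC(C)=CCc1cc(-c2oc3c(CC=C(C)C)c(O)ccc3c2C=O)c(O)cc1O | target

## Summary

Total step count: 9.
Longest linear sequence: 8 steps (3 → 5 → 6 → 8 → 9 → 11 → 13 → 14 → 17; steps 2–9). Ketone 2 is made in one step on the side.

## Three steps most likely to fail, with fallbacks

**Step 9 (double Stille on an unprotected, electron-rich dibromo-triphenol).** Oxidative addition next to phenols may be slow and the acidic OH groups may protonate the allylstannane. The fallback replaces the protecting-group-free coupling by protect–couple–deprotect, setting out from 14 and returning at 17. Compound 14 is peracetylated (Ac2O, pyridine, cat. DMAP, CH2Cl2, rt) to 7-bromo-2-(2,4-diacetoxy-5-bromophenyl)-3-formyl-1-benzofuran-6-yl acetate F1. This non-acidic, less electron-rich dibromide is coupled with stannane 15 (Pd(PPh3)4, toluene, 100 °C) to 2-[2,4-diacetoxy-5-(3-methylbut-2-en-1-yl)phenyl]-3-formyl-7-(3-methylbut-2-en-1-yl)-1-benzofuran-6-yl acetate F2. Mild methanolysis (K2CO3, MeOH, rt), which touches neither the prenyl groups nor the aldehyde, then gives 17.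

**Step 7 (regiochemistry of the furan closure: 3-formyl-2-aryl versus 3-aroyl).** If the 3-aroylbenzofuran competes, the fallback masks the aldehyde carbon so that the phenol can only close onto the ketone, setting out from 11 and returning at 13. Compound 11 is treated with ethane-1,2-dithiol (1.1 equiv) and BF3·OEt2 in CH2Cl2 at 0 °C, which opens the cyclic O,O-acetal to 2-(3-bromo-2,4-dihydroxyphenyl)-1-(5-bromo-2,4-dimethoxyphenyl)-2-(1,3-dithiolan-2-yl)ethanone F3. Cyclodehydration of the free phenol onto the ketone (p-TsOH, toluene, 80 °C) gives 7-bromo-2-(5-bromo-2,4-dimethoxyphenyl)-3-(1,3-dithiolan-2-yl)-1-benzofuran-6-ol F4. Non-oxidative transthioacetalisation (glyoxylic acid hydrate, AcOH, cat. HCl, rt) then unmasks the aldehyde to give 13.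

**Step 5 (iodine(III) oxidative aryl shift with acid-labile MOM ethers on electron-rich rings).** If MOM loss or ring oxidation intervenes, the fallback reaches the same carbon skeleton without an oxidant on the arenes, by an epoxide rearrangement with 1,2-acyl shift, setting out from 8 and returning at 11. Chalcone 8 is epoxidised under Weitz–Scheffer conditions (30% H2O2, NaOH, MeOH/THF, 0 °C) to trans-[3-(3-bromo-2,4-bis(methoxymethoxy)phenyl)oxiran-2-yl](5-bromo-2,4-dimethoxyphenyl)methanone F5. Brief treatment with BF3·OEt2 (CH2Cl2, −40 °C) opens the epoxide at the benzylic carbon and the aroyl group migrates (House–Meinwald rearrangement) to give 2-[3-bromo-2,4-bis(methoxymethoxy)phenyl]-3-(5-bromo-2,4-dimethoxyphenyl)-3-oxopropanal F6. HCl in MeOH at rt then removes the MOM groups and closes the lactol methyl ether, giving 11.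

## Further compounds

F1 | step 9 | 7-bromo-2-(2,4-diacetoxy-5-bromophenyl)-3-formyl-1-benzofuran-6-yl acetate | CC(=O)Oc1ccc2c(C=O)c(-c3cc(Br)c(OC(C)=O)cc3OC(C)=O)oc2c1Br
F2 | step 9 | 2-[2,4-diacetoxy-5-(3-methylbut-2-en-1-yl)phenyl]-3-formyl-7-(3-methylbut-2-en-1-yl)-1-benzofuran-6-yl acetate | CC(=O)Oc1ccc2c(C=O)c(-c3cc(CC=C(C)C)c(OC(C)=O)cc3OC(C)=O)oc2c1CC=C(C)C
F3 | step 7 | 2-(3-bromo-2,4-dihydroxyphenyl)-1-(5-bromo-2,4-dimethoxyphenyl)-2-(1,3-dithiolan-2-yl)ethanone (racemic) | O=C(C(c1ccc(O)c(Br)c1O)C1SCCS1)c1cc(Br)c(OC)cc1OC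
F4 | step 7 | 7-bromo-2-(5-bromo-2,4-dimethoxyphenyl)-3-(1,3-dithiolan-2-yl)-1-benzofuran-6-ol | Oc1ccc2c(C3SCCS3)c(-c3cc(Br)c(OC)cc3OC)oc2c1Br
F5 | step 5 | trans-[3-(3-bromo-2,4-bis(methoxymethoxy)phenyl)oxiran-2-yl](5-bromo-2,4-dimethoxyphenyl)methanone (racemic, one enantiomer drawn) | O=C([C@@H]1O[C@H]1c1ccc(OCOC)c(Br)c1OCOC)c1cc(Br)c(OC)cc1OC
F6 | step 5 | 2-[3-bromo-2,4-bis(methoxymethoxy)phenyl]-3-(5-bromo-2,4-dimethoxyphenyl)-3-oxopropanal (racemic) | O=CC(c1ccc(OCOC)c(Br)c1OCOC)C(=O)c1cc(Br)c(OC)cc1OC
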